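## Analysis of the target

Atom numbering: C1 is the quaternary carbon carrying the acetoxymethyl carbon Ca; C2 (CH2), C3 (CH–OAc), C4 (CH–OH) and C5 (CMe2) follow round ring A to the bridgehead C6; C7 is the cage methylene, C8 and C9 are the cyclopropane CH carbons, C10 is the cyclopropane carbon bearing methyl, and C11 is the CH–OAc carbon between C10 and C6. The fifteen-carbon skeleton is a nortricyclane (tricyclo[2.2.1.0(2,6)]heptane) in which bridgehead C6 is tied by the three one-carbon bridges C1, C7 and C11 to the cyclopropane C9–C8–C10, with the cyclohexane ring A (C1–C6) fused on the C1–C6 bond. Of the eight stereocentres, C6, C8, C9 and C10 are forced by the cage once C1 is fixed, so the independent elements are C1, C3, C4 and C11. Ca, the C7 bridge, the C3 acetate and the C4 hydroxyl lie on one face of ring A (C3–O and C4–O cis), and the C11 acetate points into the open sector between the C7 and C11 bridges, so that H11 sits under ring A, close to the C2 methylene. The sensitive features are a free secondary hydroxyl cis-vicinal to an acetate (acyl migration) and a cyclopropylcarbinyl oxygen at C11 (ionisation, and ring opening under electron transfer). The difficulty lies in three contiguous fully substituted carbons (C5, C6, C1) with a fourth quaternary centre at C10, in four oxygens of which exactly one stays free, and in a C11–H bond that must be made on the shielded side of the cage. The strategy rests on the C4 hydroxyl next to the gem-dimethyl carbon C5, itself bonded to quaternary C6, which is α to the oxygenated C11: this is what a 2,2-dimethyl-substituted epoxide leaves when its tertiary carbon is attacked by the enol carbon of a C11 ketone.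

## Retrosynthetic reasoning

End game and protecting groups. Target 30 is traced to the silyl ether 29, the triol 28 and the dibenzyl ether 27. The key step liberates O4 as the only free hydroxyl, and O4 is the one oxygen that stays unacylated in 30. It is therefore capped once as a silyl ether (21) and uncovered last, while Ca–O and O3 travel as benzyl ethers and are exchanged for acetates together with O11.

C11–H bond. Alcohol 27 is traced to ketone 26. The cut is forced because C11 is a carbonyl in the key step. Any hydride reagent would approach C11 of 26 from the open sector next to C7 and push the oxygen under ring A, the wrong epimer. The forward step is therefore a reversible hydride transfer, which lets the oxygen settle in the open sector.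

Cyclopropane. In 26 the bonds C8–C9 and C8–C10 are cut together, which leads through pyrazoline 25 and diazoalkane 24 to tosylhydrazone 23, aldehyde 22 and the allyl compound 21. The cut is made here because C9=C10 is then the alkene of an enone, the natural partner for a nucleophilic diazo carbon, and both bonds form on the face that already carries C7. What remains is a cis-fused bicyclic enone.

Key disconnection. Alcohol 20 is cut at C5–C6 to give the epoxy silyl dienol ether 19. This one cut removes ring A and the adjacency of three fully substituted carbons, leaving a cyclopentadiene whose only quaternary carbon is C1, and it explains the C4 hydroxyl. Cutting C1–C6 or C1–C2 instead would require joining two fully substituted carbons without the help of a tertiary cation. The forward reaction has to join a tetrasubstituted enol ether carbon to the tertiary epoxide carbon, at C5 and not at C4.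

Precursor assembly. Dienol ether 19 comes from ketone 18 by enol silylation, 18 from alkene 17 by reagent-controlled oxygen transfer, and 17 from cyclopentenone 15 by α′-allylation with 16. The C6 centre created in 17 is of no consequence because it is flattened again in 19.

Cyclopentenone and the C1 centre. The C9=C10 bond of 15 is cut by a retro-aldol condensation to the γ-keto aldehyde 13. The C3 centre is too remote to steer an alkylation at C1 of an open-chain aldehyde, so the quaternary carbon is built inside the rigid bicyclic lactam 3 by two successive enolate alkylations (5, then 7). The lactam is then unmasked (11 to 13) as the keto aldehyde.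

Side chain. While the keto aldehyde is still masked, the C3–C4 bond is cut in enone 9 to the N-methoxy-N-methylamide 7 and the alkenyl Grignard reagent 8. C3 is set by catalyst-controlled reduction (10) and protected (11).

Lactam. Compound 3 is the condensation product of the amino alcohol 1 and the keto acid 2, whose ethyl ketone supplies C10 and its methyl group.

## Alternatives that were turned down

Alternative 1: The C1–C6 and C8–C9 bonds are cut as an intramolecular Diels–Alder reaction. A 2-siloxycyclopentadiene unit (C6=C11–C10=C8) adds to a (Z)-3-bromoacrylate unit (C1=C9) tethered through C2–C5, giving the bromo ester silyl enol ether A1.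
- For: ring A, the bicyclic core and both quaternary carbons C1 and C6 arise in one pericyclic step with fixed relative configuration, and the bromide is placed for a later C9–C10 closure. On predictability of the bond between the two quaternary carbons this is at least as strong as a cationic closure.
- Against: the diene has an sp3 CH2 (C7) in the ring, so 1,5-hydrogen shifts can move the double bonds before the cycloaddition. Both bonding termini are fully substituted, and the facial choice depends on remote tether centres. A1 still needs the cyclopropane closure, reduction of the ester to Ca, and a C11 carbonyl reduction with the same facial problem as in 26.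
- Comparison: the chosen route offers a dienol ether (19) that cannot isomerise because C1 is quaternary, and it delivers the C4 oxygen directly in the bond-forming step.

Alternative 2: The C1–C9 bond is cut as a Nazarov closure, and C6–C7 with C8–C10 as capture of the resulting oxyallyl cation by a vinyl group on C9. The forward step would start from a cyclohexenyl dienyl ketone and give the cage ketone carbonate A2. The Lewis acid would be Me2AlCl A3.
- For: three C–C bonds and three rings form in one operation from a monocyclic substrate. In step economy this is clearly stronger than the chosen route.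
- Against: the conrotatory closure must create quaternary C1 with a sense dictated only by the ring A stereocentres. The capture has to close a three-membered ring through a strained bridging arrangement, with a weakly nucleophilic vinyl group passing through a secondary cation. Proton loss and 1,2-shifts of the oxyallyl cation compete, and the carbonate carbonyl competes with the dienone for A3. A2 again ends as a C11 ketone.
- Comparison: the chosen route spreads these events over separately controllable steps, each stereocentre tied to one named control element.

Alternative 3: The C1–C9 and C10–C11 bonds are cut as a radical cascade. Hydrogen-atom transfer to the ring A alkene gives a C1 radical, which adds to a pendant 1-methylcyclopropene; the cyclopropyl radical then adds to the C11 aldehyde to give alcohol A4. The catalyst would be Fe(acac)3 A5 and the hydrogen source PhSiH3 A6.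
- For: C11 is formed directly at the alcohol level under neutral conditions, so no late ketone reduction is needed. If the aldehyde face were controlled, this would avoid the weakest point of the chosen route.
- Against: the strained cyclopropene is a better hydrogen-atom acceptor than the ring A alkene, so hydrogen-atom transfer from A5 and A6 is likely to start the cascade at the wrong π bond. Addition of a carbon radical to an aldehyde carbon gives an alkoxy radical that fragments back. The C11 configuration depends on an uncontrolled aldehyde rotamer. The cyclopropene-bearing substrate is long to make and fragile.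
- Comparison: the chosen route uses only closed-shell steps of known type and confines its real uncertainty to one bond formation.

Key step: step 11

Remark: deprotonated or metal-bound forms of a substrate (enolates, alkoxides, chelates) that are made and consumed within one step are treated as part of the conditions and carry no number.
Remark: 4-oxohexanoic acid and both enantiomers of the ketone catalyst of the Shi epoxidation are taken as purchasable.

## Route

Step 1
Reactants: 1 L-valinol; 2 4-oxohexanoic acid
Product: 3 (3S,7aR)-7a-ethyl-3-(propan-2-yl)tetrahydropyrrolo[2,1-b][1,3]oxazol-5(6H)-one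
Conditions: PhMe, reflux, Dean–Stark trap, TsOH (cat.)
Reagents that add atoms: none
Why: Cyclodehydration of an amino alcohol with a γ-keto acid (N,O-ketal formation and lactamisation) should give the cis-fused bicyclic lactam; the valinol centre places isopropyl and the angular ethyl group on the same, convex face under thermodynamic control.

Step 2
Reactants: 3 bicyclic lactam; 4 benzyl chloromethyl ether
Product: 5 6-[(benzyloxy)methyl] lactam (both C6 epimers)
Conditions: LiN(iPr)2, THF, −78 °C; then 4, −78 to −40 °C
Reagents that add atoms: none
Why: Amide enolate alkylation with a highly reactive α-chloro ether brings in Ca with its benzyl ether; the configuration at C6 does not matter because the centre is enolised again in step 3.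

Step 3
Reactants: 5 monoalkylated lactam; 6 2-bromo-N-methoxy-N-methylacetamide
Product: 7 6,6-disubstituted lactam with CH2OBn on the face of the angular ethyl group and CH2C(=O)N(OMe)Me on the opposite face
Conditions: LiN(iPr)2, THF, −78 °C; then 6, −78 to −30 °C
Reagents that add atoms: none
Why: Second enolate alkylation creates the quaternary carbon (the later C1). The electrophile should enter on the face away from the 1,3-related angular ethyl group and the isopropyl group, so the group introduced first ends syn to ethyl. The enolate is kept cold to suppress loss of benzyloxide from its β-position.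

Step 4
Reactants: 7 lactam amide; 8 2-methylprop-1-enylmagnesium bromide
Product: 9 lactam enone with a CH2C(=O)CH=CMe2 side chain
Conditions: THF, 0 °C; aq. NH4Cl
Reagents that add atoms: none
Why: Weinreb ketone synthesis: the chelated tetrahedral adduct survives until work-up, so a single alkenyl group adds; the tertiary lactam carbonyl next to a quaternary carbon is inert at this temperature.

Step 5
Reactants: 9 lactam enone
Product: 10 lactam with a (2S)-2-hydroxy-4-methylpent-3-enyl side chain
Conditions: (R)-2-methyl-CBS-oxazaborolidine (0.2 equiv), BH3·SMe2, THF, −40 °C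
Reagents that add atoms: none
Why: Corey–Bakshi–Shibata reduction: the alkenyl group acts as the large substituent and the (R)-catalyst should deliver hydride to give the (S)-carbinol at C3. Control is by the catalyst and the lactam centres are remote; the alcohol is carried on without delay.

Step 6
Reactants: 10 allylic alcohol
Product: 11 lactam with a (2S)-2-(benzyloxy)-4-methylpent-3-enyl side chain
Conditions: NaH, BnBr, Bu4NI, THF/DMF, 0 °C to rt
Reagents that add atoms: benzyl bromide, BrCc1ccccc1
Why: Williamson etherification of a secondary allylic alkoxide; the lactam has no enolisable position left, so the base has no second site of attack.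

Step 7
Reactants: 11 dibenzyl ether lactam
Product: 15 (4R)-4-[(benzyloxy)methyl]-4-[(2S)-2-(benzyloxy)-4-methylpent-3-en-1-yl]-2-methylcyclopent-2-en-1-one, via carbinolamine 12 (not isolated), via keto aldehyde 13 (not isolated), via aldol adduct 14 (not isolated)
Conditions: NaAlH2(OCH2CH2OMe)2, PhMe, 0 °C to rt; 1 M Bu4NH2PO4, EtOH/H2O, reflux; then KOH, EtOH, rt
Reagents that add atoms: water, O
Why: Partial reduction of the lactam to the carbinolamine, hydrolysis of the N,O-ketal to the γ-keto aldehyde (releasing valinol) and intramolecular aldol condensation of the ethyl ketone CH2 onto the aldehyde should give the 2-methylcyclopentenone. The aldehyde is α-quaternary, so C1 cannot epimerise, and only the five-membered aldol mode is open.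

Step 8
Reactants: 15 cyclopentenone; 16 allyl bromide
Product: 17 5-allyl cyclopentenone (both C5 epimers; C6 in the target numbering)
Conditions: LiN(iPr)2, THF, −78 °C; then 16, −78 to −20 °C
Reagents that add atoms: none
Why: Kinetic α′-enolate alkylation of an enone whose γ-position is blocked by the quaternary carbon; the new centre is erased in step 10, so no selectivity is needed.

Step 9
Reactants: 17 allylated cyclopentenone
Product: 18 epoxy ketone with a (2S)-3,3-dimethyloxiran-2-yl group (C4 S, C3 S)
Conditions: L-fructose-derived ketone catalyst of the Shi epoxidation (0.3 equiv), KHSO5, K2CO3, Bu4NHSO4, MeCN/CH2(OMe)2/H2O (pH 10.5), 0 °C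
Reagents that add atoms: potassium peroxymonosulfate, [K+].[O-]S(=O)(=O)OO
Why: Shi epoxidation: the electron-rich trisubstituted alkene should react well ahead of the terminal allyl alkene and the electron-poor enone. By the spiro transition-state model this catalyst enantiomer delivers oxygen to the face that gives the (S)-epoxide at C4, and attack anti to the allylic benzyloxy group in the hydrogen-eclipsed conformer points the same way.

Step 10
Reactants: 18 epoxy ketone
Product: 19 trimethylsilyl dienol ether (1-allyl-3-methyl-2-(trimethylsilyloxy)cyclopenta-1,3-diene with the quaternary C1 and the epoxy ether chain)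
Conditions: LiN(iPr)2, Me3SiCl, THF, −78 °C (in situ quench); pentane, filtration
Reagents that add atoms: chlorotrimethylsilane, C[Si](C)(C)Cl
Why: C6–H is the only acidic hydrogen, so deprotonation gives one cross-conjugated enolate, which is silylated on oxygen as it forms and so has no time to attack the epoxide; both C6 epimers of 18 converge.

Step 11
Reactants: 19 epoxy silyl dienol ether
Product: 20 cis-fused 7a-allyl-5-(benzyloxy)-3a-[(benzyloxy)methyl]-6-hydroxy-2,7,7-trimethyl-3a,4,5,6,7,7a-hexahydro-1H-inden-1-one (Ca, allyl, C3–O and C4–O on one face)
Conditions: TiCl4 (1.1 equiv), 2,6-di-tert-butyl-4-methylpyridine, CH2Cl2, −78 °C; aq. NaHCO3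
Reagents that add atoms: none
Why: TiCl4 binds the epoxide oxygen and loosens the C5–O bond, because positive charge is tolerated at the tertiary C5 and not at C4, which has the electron-withdrawing C3 benzyloxy neighbour; C6, the only nucleophilic carbon of the cross-conjugated dienol ether (C1 is quaternary, so the diene cannot shift), then bonds to C5 and the trimethylsilyl group is lost to return the C11 enone. The closest known reaction type is the Lewis-acid-promoted intramolecular opening of a trisubstituted epoxide at its tertiary carbon by a silyl enol ether, an epoxide-initiated cyclisation of the Mukaiyama kind. Ring A closes in the 6-endo mode with respect to the epoxide (both epoxide carbons end in the ring and the oxygen stays on C4) and exo with respect to the enol double bond. The one new stereocentre, C6, is controlled by C1: the C2 tether hangs from one face of the flat cyclopentadiene and can bring C5 only to that face, so the ring fusion is cis and the allyl group ends cis to Ca. C4 keeps its configuration and C5 carries two methyl groups, so the sense of substitution at C5 leaves no stereochemical trace. The step needs attack at C5 and not C4 (secured by the cationic bias and by C4 being deactivated) and C–C bond formation ahead of hydride shift from C4, proton loss to an isopropenyl group and chloride capture (favoured by −78 °C and by the nucleophile being held within reach). Backside attack at C5 places the C4 oxygen equatorial on the nascent ring A, and for this diastereomer that means either a chair with Ca, the C3 benzyloxy group and one C5 methyl group all axial on one face or a boat-like arrangement; a strongly ionising Lewis acid is therefore chosen so that C5–O cleavage runs well ahead of C–C bond formation and strict alignment is not required.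

Step 12
Reactants: 20 hydrindenone alcohol
Product: 21 C4 tert-butyldimethylsilyl ether of 20
Conditions: tBuMe2SiOTf, 2,6-lutidine, CH2Cl2, 0 °C
Reagents that add atoms: tert-butyldimethylsilyl trifluoromethanesulfonate, CC(C)(C)[Si](C)(C)OS(=O)(=O)C(F)(F)F
Why: Silylation of a hindered secondary alcohol with a silyl triflate; this is the only free hydroxyl and the one that must stay unacylated, and the enone has no enolisable hydrogen.

Step 13
Reactants: 21 allyl silyl ether
Product: 22 aldehyde (C6–CH2–CHO; C8 is the aldehyde carbon)
Conditions: OsO4 (2 mol %), NaIO4, 2,6-lutidine, dioxane/H2O, rt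
Reagents that add atoms: osmium tetroxide, O=[Os](=O)(=O)=O; sodium periodate, [Na+].[O-]I(=O)(=O)=O
Why: Lemieux–Johnson oxidation: the terminal alkene is dihydroxylated and cleaved, while the hindered, electron-poor, trisubstituted enone alkene should not be touched.

Step 14
Reactants: 22 aldehyde
Product: 23 aldehyde tosylhydrazone
Conditions: TsNHNH2, THF, rt
Reagents that add atoms: 4-methylbenzenesulfonohydrazide, Cc1ccc(cc1)S(=O)(=O)NN
Why: Hydrazone condensation; the aldehyde reacts and the C11 ketone, flanked by a quaternary carbon and an α-substituted alkene, does not.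

Step 15
Reactants: 23 tosylhydrazone
Product: 26 cage ketone (C11 ketone; C4 silyl ether; C3 and Ca benzyl ethers), via diazoalkane 24 (not isolated), via pyrazoline 25 (not isolated)
Conditions: NaH, THF, 0 °C to rt; then PhMe, 110 °C
Reagents that add atoms: none
Why: Aprotic Bamford–Stevens decomposition of the sodium salt gives the diazoalkane, which adds as a 1,3-dipole across the enone with its carbon on the β-carbon C9 and its terminal nitrogen on C10; the α-keto pyrazoline then loses N2 with closure of C8–C10. The two-carbon tether sits on the Ca face, so C8, C9 and C10 can form in one sense only, and the methyl group on C10 is turned outward.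

Step 16
Reactants: 26 cage ketone
Product: 27 C11 alcohol with the hydroxyl in the sector between the C7 and C11 bridges (cis to C7 and Ca)
Conditions: Al(OiPr)3 (excess), i-PrOH/PhMe, 110 °C, sealed tube, prolonged (equilibrating)
Reagents that add atoms: none
Why: Meerwein–Ponndorf–Verley reduction run under equilibrating conditions: hydride transfer is reversible, the epimer with oxygen under ring A is strained by contact with the C2 methylene, and its exposed C11–H is readily given back, so the mixture should drain to the epimer with oxygen in the open sector, as in the equilibration of bicyclic carbinols of the borneol type. No electron transfer is involved, so the conjugated cyclopropane is not opened.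

Step 17
Reactants: 27 dibenzyl ether
Product: 28 triol (Ca–OH, C3–OH, C11–OH) with the C4 silyl ether
Conditions: H2 (1 atm), Pd(OH)2/C, EtOAc/EtOH, rt
Reagents that add atoms: none
Why: Hydrogenolysis of two benzyl ethers; an unactivated, fully alkyl-substituted cyclopropane and the silyl ether should survive these mild conditions.

Step 18
Reactants: 28 triol
Product: 29 triacetate with the C4 silyl ether
Conditions: Ac2O, DMAP, pyridine, rt to 40 °C
Reagents that add atoms: acetic anhydride, CC(=O)OC(C)=O
Why: Nucleophile-catalysed acylation of all three free hydroxyls; no selectivity is needed because O4 is masked, and DMAP copes with the hindered C3 and C11 positions.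

Step 19
Reactants: 29 triacetate silyl ether
Product: 30 target triacetate with free C4 hydroxyl
Conditions: HF·pyridine, pyridine/THF, 0 °C to rt
Reagents that add atoms: none
Why: Fluoride cleavage of the Si–O bond under buffered, mildly acidic conditions, which leave acetates alone and disfavour 1,2-acetyl migration from O3 to the neighbouring cis O4.

## Compound list

1 | L-valinol, (2S)-2-amino-3-methylbutan-1-ol | CC(C)[C@H](N)CO | starting material
2 | 4-oxohexanoic acid | CCC(=O)CCC(=O)O | starting material
3 | (3S,7aR)-7a-ethyl-3-(propan-2-yl)tetrahydropyrrolo[2,1-b][1,3]oxazol-5(6H)-one, cis-fused, isopropyl and ethyl on the same face | O=C1CC[C@@]2(CC)OC[C@H](C(C)C)N12 | intermediate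
4 | benzyl chloromethyl ether | ClCOCc1ccccc1 | starting material
5 | 6-[(benzyloxy)methyl] derivative of 3, both C6 epimers | O=C1C(COCc3ccccc3)C[C@@]2(CC)OC[C@H](C(C)C)N12 | intermediate
6 | 2-bromo-N-methoxy-N-methylacetamide | CON(C)C(=O)CBr | starting material
7 | 6-[(benzyloxy)methyl]-6-[2-(methoxy(methyl)amino)-2-oxoethyl] lactam, CH2OBn syn to the angular ethyl group | O=C1[C@@](COCc3ccccc3)(CC(=O)N(C)OC)C[C@@]2(CC)OC[C@H](C(C)C)N12 | intermediate
8 | 2-methylprop-1-enylmagnesium bromide | CC(C)=C[Mg]Br | starting material
9 | 6-[(benzyloxy)methyl]-6-(4-methyl-2-oxopent-3-enyl) lactam, quaternary centre as in 7 | O=C1[C@@](COCc3ccccc3)(CC(=O)C=C(C)C)C[C@@]2(CC)OC[C@H](C(C)C)N12 | intermediate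
10 | 6-[(benzyloxy)methyl]-6-[(2S)-2-hydroxy-4-methylpent-3-enyl] lactam | O=C1[C@@](COCc3ccccc3)(C[C@H](O)C=C(C)C)C[C@@]2(CC)OC[C@H](C(C)C)N12 | intermediate
11 | 6-[(benzyloxy)methyl]-6-[(2S)-2-(benzyloxy)-4-methylpent-3-enyl] lactam | O=C1[C@@](COCc3ccccc3)(C[C@H](OCc3ccccc3)C=C(C)C)C[C@@]2(CC)OC[C@H](C(C)C)N12 | intermediate
12 | carbinolamine from reduction of the lactam carbonyl of 11 (C5–OH, either epimer) | OC1[C@@](COCc3ccccc3)(C[C@H](OCc3ccccc3)C=C(C)C)C[C@@]2(CC)OC[C@H](C(C)C)N12 | intermediate
13 | 2-[(benzyloxy)methyl]-2-[(2S)-2-(benzyloxy)-4-methylpent-3-en-1-yl]-4-oxohexanal, quaternary centre as in 7 | O=C[C@@](COCc1ccccc1)(C[C@H](OCc1ccccc1)C=C(C)C)CC(=O)CC | intermediate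
14 | aldol adduct, 3-hydroxy-2-methylcyclopentanone bearing the quaternary carbon of 13 (new centres unassigned) | CC1C(O)[C@@](COCc2ccccc2)(C[C@H](OCc2ccccc2)C=C(C)C)CC1=O | intermediate
15 | (4R)-4-[(benzyloxy)methyl]-4-[(2S)-2-(benzyloxy)-4-methylpent-3-en-1-yl]-2-methylcyclopent-2-en-1-one | CC1=C[C@@](COCc2ccccc2)(C[C@H](OCc2ccccc2)C=C(C)C)CC1=O | intermediate
16 | allyl bromide | C=CCBr | starting material
17 | 5-allyl derivative of 15, both C5 epimers, quaternary centre unchanged | CC1=C[C@@](COCc2ccccc2)(C[C@H](OCc2ccccc2)C=C(C)C)C(CC=C)C1=O | intermediate
18 | 5-allyl-4-[(benzyloxy)methyl]-4-{(2S)-2-(benzyloxy)-2-[(2S)-3,3-dimethyloxiran-2-yl]ethyl}-2-methylcyclopent-2-en-1-one, both C5 epimers | CC1=C[C@@](COCc2ccccc2)(C[C@H](OCc2ccccc2)[C@@H]2OC2(C)C)C(CC=C)C1=O | intermediate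
19 | trimethylsilyl dienol ether of 18: 1-allyl-3-methyl-2-(trimethylsilyloxy)cyclopenta-1,3-diene with C5 of the ring carrying CH2OBn and the epoxy ether chain | C=CCC1=C(O[Si](C)(C)C)C(C)=C[C@@]1(COCc2ccccc2)C[C@H](OCc2ccccc2)[C@@H]1OC1(C)C | intermediate
20 | cis-fused 7a-allyl-5-(benzyloxy)-3a-[(benzyloxy)methyl]-6-hydroxy-2,7,7-trimethyl-3a,4,5,6,7,7a-hexahydro-1H-inden-1-one; CH2OBn, allyl, 5-OBn and 6-OH on one face | c1ccccc1COC[C@]12C[C@H](OCc3ccccc3)[C@H](O)C(C)(C)[C@@]1(CC=C)C(=O)C(C)=C2 | intermediate
21 | 6-O-tert-butyldimethylsilyl ether of 20 | c1ccccc1COC[C@]12C[C@H](OCc3ccccc3)[C@H](O[Si](C)(C)C(C)(C)C)C(C)(C)[C@@]1(CC=C)C(=O)C(C)=C2 | intermediate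
22 | aldehyde from cleavage of the allyl group of 21 (7a-CH2CHO) | c1ccccc1COC[C@]12C[C@H](OCc3ccccc3)[C@H](O[Si](C)(C)C(C)(C)C)C(C)(C)[C@@]1(CC=O)C(=O)C(C)=C2 | intermediate
23 | 4-methylbenzenesulfonylhydrazone of aldehyde 22 | c1ccccc1COC[C@]12C[C@H](OCc3ccccc3)[C@H](O[Si](C)(C)C(C)(C)C)C(C)(C)[C@@]1(CC=NNS(=O)(=O)c3ccc(C)cc3)C(=O)C(C)=C2 | intermediate
24 | diazoalkane from 23 (7a-CH2CH=N2) | c1ccccc1COC[C@]12C[C@H](OCc3ccccc3)[C@H](O[Si](C)(C)C(C)(C)C)C(C)(C)[C@@]1(CC=[N+]=[N-])C(=O)C(C)=C2 | intermediate
25 | 1-pyrazoline from cycloaddition across C9=C10 (C8–C9 and N–C10 bonds on the Ca face) | c1ccccc1COC[C@]12C[C@H](OCc3ccccc3)[C@H](O[Si](C)(C)C(C)(C)C)C(C)(C)[C@]13C[C@@H]4[C@H]2[C@@](C)(N=N4)C3=O | intermediate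
26 | nortricyclane cage ketone: C11 ketone, C4 silyl ether, C3 and Ca benzyl ethers | c1ccccc1COC[C@]12C[C@H](OCc3ccccc3)[C@H](O[Si](C)(C)C(C)(C)C)C(C)(C)[C@]13C[C@@H]1[C@H]2[C@]1(C)C3=O | intermediate
27 | C11 alcohol of 26, hydroxyl cis to the C7 bridge and Ca | c1ccccc1COC[C@]12C[C@H](OCc3ccccc3)[C@H](O[Si](C)(C)C(C)(C)C)C(C)(C)[C@]13C[C@@H]1[C@H]2[C@]1(C)[C@H]3O | intermediate
28 | triol (Ca–OH, C3–OH, C11–OH) with C4 silyl ether | OC[C@]12C[C@H](O)[C@H](O[Si](C)(C)C(C)(C)C)C(C)(C)[C@]13C[C@@H]1[C@H]2[C@]1(C)[C@H]3O | intermediate
29 | Ca, C3, C11 triacetate with C4 silyl ether | CC(=O)OC[C@]12C[C@H](OC(C)=O)[C@H](O[Si](C)(C)C(C)(C)C)C(C)(C)[C@]13C[C@@H]1[C@H]2[C@]1(C)[C@H]3OC(C)=O | intermediate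
30 | CNP0197219.1: Ca, C3, C11 triacetate with free C4 hydroxyl | CC(=O)OC[C@]12C[C@H](OC(C)=O)[C@H](O)C(C)(C)[C@]13C[C@@H]1[C@H]2[C@]1(C)[C@H]3OC(C)=O | target

## Step count and least certain steps

Total: 19 steps. Longest linear sequence: 19 steps (from 1 and 2 to 30); the route is linear.

**Step 11 (key step).** What may go wrong: bond formation between the tetrasubstituted C6 and the tertiary C5 is slow, because three fully substituted carbons become contiguous. Backside alignment of C6, C5 and the leaving oxygen is open to this diastereomer only through a chair with three axial groups on one face (Ca, the C3 benzyloxy group, a C5 methyl) or through a boat-like arrangement. Hydride migration from C4 to C5 (ending in a C4 carbonyl), proton loss from a C5 methyl group, chloride capture, or participation of the Ca benzyl ether oxygen at the activated epoxide may then overtake the cyclisation.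
Fallback: let the ring close through the stereoelectronically matched epimer and correct C4 afterwards. Setting out from 17, epoxidation with the D-fructose-derived ketone catalyst and KHSO5 should give the C4-epimeric epoxy ketone F1, and LiN(iPr)2/Me3SiCl its silyl dienol ether F2. With TiCl4, F2 can close ring A through a chair in which Ca, the C3 benzyloxy group and the C4 oxygen are all equatorial and the C4–O bond is anti to C6, giving the C4-epimeric hydrindenone alcohol F3. Dess–Martin oxidation gives the C4 ketone F4. NaBH4 in MeOH/CH2Cl2 at −78 °C should reduce the α-alkoxy ketone in preference to the hindered enone, with hydride arriving anti to the neighbouring C3–O bond (polar Felkin–Anh control), so that the hydroxyl ends cis to the benzyloxy group, which returns the route at 20.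

**Step 16.** What may go wrong: hydride transfer to the shielded face of C11 may be too slow for the equilibrium to be reached, so the kinetically formed epimer with oxygen under ring A persists.
Fallback: set the C11 oxygen before the cage exists, by inversion. Setting out from 21, NaBH4/CeCl3·7H2O (Luche reduction) should deliver hydride from the allyl face and give the allylic alcohol F5 with hydroxyl trans to the allyl group. A Mitsunobu reaction (4-nitrobenzoic acid, PPh3, diisopropyl azodicarboxylate) inverts C11 to the 4-nitrobenzoate F6. OsO4/NaIO4 gives the aldehyde F7 and TsNHNH2 the tosylhydrazone F8. NaH followed by heating gives the diazoalkane F9, which adds across the now unactivated C9=C10 alkene to the pyrazoline F10; photolysis or heating at 140 °C expels N2 to give the cage ester F11. K2CO3 in MeOH removes the ester and returns the route at 27.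

**Step 15.** What may go wrong: the diazoalkane may lose N2 before it adds, with 1,2-hydrogen shift to a vinyl group or azine formation, or the pyrazoline may fail to extrude N2 cleanly at the chosen temperature.
Fallback: close the cyclopropane by conjugate addition and 1,3-elimination in place of a dipolar addition. Setting out from 22, NaBH4 at −78 °C reduces the aldehyde to the primary alcohol F12. An Appel reaction (I2, PPh3, imidazole) gives the iodide F13, and PhSO2Na in DMF the phenyl sulfone F14. With KOtBu in THF the α-sulfonyl carbanion should add to C9 of the enone, and the resulting C10 enolate should displace benzenesulfinate from C8 (Michael-initiated ring closure by 1,3-elimination of a sulfinate), which returns the route at 26.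

**Step 3.** What may go wrong: proton transfer from the α-bromo amide to the hindered enolate, loss of benzyloxide from the β-alkoxy enolate, or poor facial selectivity in forming the quaternary carbon.
Fallback: use an electrophile without acidic hydrogens and build the enone from it. Setting out from 5, LiN(iPr)2 and allyl bromide (16) should give the 6-allyl lactam F15 with the same facial sense. OsO4/NaIO4 gives the aldehyde F16, Grignard reagent 8 the allylic alcohol F17 as a mixture of carbinol epimers, and Dess–Martin oxidation returns the route at 9.

## Further compounds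

F1 | step 11 | C4-epimeric epoxy ketone, (2R)-3,3-dimethyloxiran-2-yl epimer of 18 | CC1=C[C@@](COCc2ccccc2)(C[C@H](OCc2ccccc2)[C@H]2OC2(C)C)C(CC=C)C1=O
F2 | step 11 | trimethylsilyl dienol ether of F1 | C=CCC1=C(O[Si](C)(C)C)C(C)=C[C@@]1(COCc2ccccc2)C[C@H](OCc2ccccc2)[C@H]1OC1(C)C
F3 | step 11 | C4-epimeric hydrindenone alcohol (6-OH trans to 5-OBn) | c1ccccc1COC[C@]12C[C@H](OCc3ccccc3)[C@@H](O)C(C)(C)[C@@]1(CC=C)C(=O)C(C)=C2
F4 | step 11 | C4 ketone (hydrindene-1,6-dione) | c1ccccc1COC[C@]12C[C@H](OCc3ccccc3)C(=O)C(C)(C)[C@@]1(CC=C)C(=O)C(C)=C2
F5 | step 16 | C11 allylic alcohol from 21, hydroxyl trans to the allyl group | c1ccccc1COC[C@]12C[C@H](OCc3ccccc3)[C@H](O[Si](C)(C)C(C)(C)C)C(C)(C)[C@@]1(CC=C)[C@@H](O)C(C)=C2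
F6 | step 16 | C11-inverted 4-nitrobenzoate, ester cis to the allyl group | c1ccccc1COC[C@]12C[C@H](OCc3ccccc3)[C@H](O[Si](C)(C)C(C)(C)C)C(C)(C)[C@@]1(CC=C)[C@H](OC(=O)c3ccc(cc3)[N+](=O)[O-])C(C)=C2
F7 | step 16 | aldehyde from cleavage of the allyl group of F6 | c1ccccc1COC[C@]12C[C@H](OCc3ccccc3)[C@H](O[Si](C)(C)C(C)(C)C)C(C)(C)[C@@]1(CC=O)[C@H](OC(=O)c3ccc(cc3)[N+](=O)[O-])C(C)=C2
F8 | step 16 | tosylhydrazone of F7 | c1ccccc1COC[C@]12C[C@H](OCc3ccccc3)[C@H](O[Si](C)(C)C(C)(C)C)C(C)(C)[C@@]1(CC=NNS(=O)(=O)c3ccc(C)cc3)[C@H](OC(=O)c3ccc(cc3)[N+](=O)[O-])C(C)=C2
F9 | step 16 | diazoalkane from F8 | c1ccccc1COC[C@]12C[C@H](OCc3ccccc3)[C@H](O[Si](C)(C)C(C)(C)C)C(C)(C)[C@@]1(CC=[N+]=[N-])[C@H](OC(=O)c3ccc(cc3)[N+](=O)[O-])C(C)=C2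
F10 | step 16 | pyrazoline from F9 | c1ccccc1COC[C@]12C[C@H](OCc3ccccc3)[C@H](O[Si](C)(C)C(C)(C)C)C(C)(C)[C@]13C[C@@H]4[C@H]2[C@@](C)(N=N4)[C@H]3OC(=O)c4ccc(cc4)[N+](=O)[O-]
F11 | step 16 | cage C11 4-nitrobenzoate | c1ccccc1COC[C@]12C[C@H](OCc3ccccc3)[C@H](O[Si](C)(C)C(C)(C)C)C(C)(C)[C@]13C[C@@H]1[C@H]2[C@]1(C)[C@H]3OC(=O)c3ccc(cc3)[N+](=O)[O-]
F12 | step 15 | primary alcohol from reduction of aldehyde 22 | c1ccccc1COC[C@]12C[C@H](OCc3ccccc3)[C@H](O[Si](C)(C)C(C)(C)C)C(C)(C)[C@@]1(CCO)C(=O)C(C)=C2
F13 | step 15 | primary iodide from F12 | c1ccccc1COC[C@]12C[C@H](OCc3ccccc3)[C@H](O[Si](C)(C)C(C)(C)C)C(C)(C)[C@@]1(CCI)C(=O)C(C)=C2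
F14 | step 15 | phenyl sulfone from F13 | c1ccccc1COC[C@]12C[C@H](OCc3ccccc3)[C@H](O[Si](C)(C)C(C)(C)C)C(C)(C)[C@@]1(CCS(=O)(=O)c3ccccc3)C(=O)C(C)=C2
F15 | step 3 | 6-allyl-6-[(benzyloxy)methyl] lactam, CH2OBn syn to the angular ethyl group | O=C1[C@@](COCc3ccccc3)(CC=C)C[C@@]2(CC)OC[C@H](C(C)C)N12
F16 | step 3 | lactam aldehyde from cleavage of the allyl group of F15 | O=C1[C@@](COCc3ccccc3)(CC=O)C[C@@]2(CC)OC[C@H](C(C)C)N12
F17 | step 3 | lactam allylic alcohol, both carbinol epimers | O=C1[C@@](COCc3ccccc3)(CC(O)C=C(C)C)C[C@@]2(CC)OC[C@H](C(C)C)N12
A1 | alternative 1 | tricyclic exo-bromo methyl ester silyl enol ether with C3/C4 acetonide | COC(=O)[C@]12C[C@@H]3OC(C)(C)O[C@@H]3C(C)(C)[C@]14C[C@@H](C(C)=C4O[Si](C)(C)C(C)(C)C)[C@@H]2Br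
A2 | alternative 2 | cage C11 ketone with Ca acetate and C3/C4 cyclic carbonate | CC(=O)OC[C@]12C[C@@H]3OC(=O)O[C@@H]3C(C)(C)[C@]14C[C@@H]1[C@H]2[C@]1(C)C4=O
A3 | alternative 2 | dimethylaluminium chloride | C[Al](C)Cl
A4 | alternative 3 | cage C11 alcohol with Ca acetate and C3/C4 acetonide | CC(=O)OC[C@]12C[C@@H]3OC(C)(C)O[C@@H]3C(C)(C)[C@]14C[C@@H]1[C@H]2[C@]1(C)[C@H]4O
A5 | alternative 3 | iron tris(acetylacetonate) | CC(=O)C=C(C)[O-].CC(=O)C=C(C)[O-].CC(=O)C=C(C)[O-].[Fe+3]
A6 | alternative 3 | phenylsilane | [SiH3]c1ccccc1
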